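**Retrosynthetic overview**

- The route rests on the CH(CH3) stereocentre that links chromene C6 to the pentenyl chain. It lies beta to the alkene carbon bonded to benzofuran C2, and that alkene carbon can be carried as a ketone carbonyl, so the three-carbon linker is a chalcone-type enone.
- Late stage: the C5 acetyl group comes from the C5 bromide (Stille coupling with a 1-ethoxyvinyl unit, acid hydrolysis, MOM removed in the same operation). The E-trisubstituted alkene comes from the Z-enol triflate of benzofuran-2-yl ketone 17 and a methylcuprate.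
- Ketone 17 comes from enone 15 by enantioselective conjugate methylation, which sets the only stereocentre.
- Enone 15 comes from a Claisen–Schmidt condensation of 2-acetylbenzofuran 13 with chromene-6-carbaldehyde 7.
- Ring order: the pyran ring of the chromene is closed in step 1 and the furan ring of the benzofuran in step 4, on separate halves; no ring forms after the two halves are joined.

Key step: step 6

Assumption: the phosphoramidite is used as the enantiomer that delivers methyl to the Si face of C3 of enone 15; that enantiomer is fixed in a trial run.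

**Route**

Step 1
Reactants: 1 4-bromo-3-methoxyphenol; 2 3-methylbut-2-enal
Product: 5 6-bromo-7-methoxy-2,2-dimethyl-2H-chromene, via dioxaborinine 3 (not isolated), via o-quinone methide 4 (not isolated)
Conditions: PhB(OH)2 (1.1 equiv), EtCO2H (cat.), toluene, reflux, Dean–Stark
Reagents that add atoms: none
Why: Phenylboronic acid-mediated ortho-specific condensation of a phenol with an enal, in which dioxaborinine 3 fragments on heating to o-quinone methide 4 and an oxa-6π electrocyclisation closes the pyran ring; attack at phenol C6 (para to OMe, unhindered) rather than C2 (flanked by OH and OMe) should give the linear 6-bromo-7-methoxy pattern, and no stereocentre is formed.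

Step 2
Reactants: 5 6-bromo-7-methoxy-2,2-dimethyl-2H-chromene
Product: 7 7-methoxy-2,2-dimethyl-2H-chromene-6-carbaldehyde, via aryllithium 6 (not isolated)
Conditions: n-BuLi, THF, −78 °C; DMF, −78 °C → rt; H2O
Reagents that add atoms: N,N-dimethylformamide (DMF) CN(C)C=O
Why: Bromine–lithium exchange next to the methoxy group is fast at −78 °C, and formylation of the aryllithium with DMF (Bouveault-type aldehyde synthesis) places the aldehyde at C6 with no regiochemical ambiguity.

Step 3
Reactants: 8 5-bromo-2,4-dihydroxybenzaldehyde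
Product: 9 5-bromo-2-hydroxy-4-(methoxymethoxy)benzaldehyde
Conditions: MOMCl (1.05 equiv), K2CO3 (1.1 equiv), acetone, 0 °C → rt
Reagents that add atoms: chloromethyl methyl ether (MOMCl) COCCl
Why: Williamson-type O-alkylation under one equivalent of weak base should take the more acidic 4-OH (para to CHO, ortho to Br), since the 2-OH is held in a hydrogen bond to the aldehyde.

Step 4
Reactants: 9 5-bromo-2-hydroxy-4-(methoxymethoxy)benzaldehyde; 10 chloroacetone
Product: 13 1-[5-bromo-6-(methoxymethoxy)-1-benzofuran-2-yl]ethan-1-one, via aryloxyacetone 11 (not isolated), via cyclic aldol 12 (not isolated)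
Conditions: K2CO3, MeCN, reflux
Reagents that add atoms: none
Why: Rap–Stoermer-type benzofuran annulation, in which O-alkylation of the free 2-OH, intramolecular aldol addition of the ketone α-CH2 to the aldehyde and dehydration build the aromatic furan ring, while the MOM acetal and aryl bromide are inert to carbonate.

Step 5
Reactants: 13 1-[5-bromo-6-(methoxymethoxy)-1-benzofuran-2-yl]ethan-1-one; 7 7-methoxy-2,2-dimethyl-2H-chromene-6-carbaldehyde
Product: 15 (E)-1-[5-bromo-6-(methoxymethoxy)-1-benzofuran-2-yl]-3-(7-methoxy-2,2-dimethyl-2H-chromen-6-yl)prop-2-en-1-one, via aldol 14 (not isolated)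
Conditions: KOH, EtOH/H2O, rt
Reagents that add atoms: none
Why: Claisen–Schmidt condensation in which the methyl ketone is the only enolisable partner and the aldehyde the only electrophile, and E1cB dehydration of aldol 14 should give the conjugated E-enone under thermodynamic control.

Step 6
Reactants: 15 (E)-1-[5-bromo-6-(methoxymethoxy)-1-benzofuran-2-yl]-3-(7-methoxy-2,2-dimethyl-2H-chromen-6-yl)prop-2-en-1-one
Product: 17 (3S)-1-[5-bromo-6-(methoxymethoxy)-1-benzofuran-2-yl]-3-(7-methoxy-2,2-dimethyl-2H-chromen-6-yl)butan-1-one, via zinc enolate 16 (not isolated)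
Conditions: Me2Zn (2.5 equiv), Cu(OTf)2 (3 mol %), Feringa phosphoramidite from BINOL and C2-symmetric bis(1-phenylethyl)amine (6 mol %, the unlike diastereomer, as whichever enantiomer leads to the 3S ketone), toluene, −20 → 0 °C, slow addition of 15; aq. NH4Cl
Reagents that add atoms: dimethylzinc (Me2Zn) C[Zn]C
Why: Me2Zn reduces Cu(OTf)2 to monovalent copper and transfers a methyl group to it; the ligand-bound methylcopper–zinc species π-binds the s-cis enone, adds at C3 to give a trivalent copper σ-alkyl and reductively eliminates, which forms the C3–CH3 bond and leaves methylzinc enolate 16 for protonation at the quench. The closest known reaction type is the copper/phosphoramidite-catalysed enantioselective 1,4-addition of dialkylzinc reagents to chalcones. No ring closes. The new stereocentre C3 is controlled by the chiral phosphoramidite on copper alone, which has to deliver methyl to the Si face of C3 to give 3S. The step needs 1,4- over 1,2-addition and one enantioface: Me2Zn does not add to the ketone without copper, the pure E geometry of 15 presents a single prochiral β-carbon, and the aryl bromide, MOM acetal and chromene alkene do not react with Me2Zn.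

Step 7
Reactants: 17 (3S)-1-[5-bromo-6-(methoxymethoxy)-1-benzofuran-2-yl]-3-(7-methoxy-2,2-dimethyl-2H-chromen-6-yl)butan-1-one
Product: 19 (1Z,3S)-1-[5-bromo-6-(methoxymethoxy)-1-benzofuran-2-yl]-3-(7-methoxy-2,2-dimethyl-2H-chromen-6-yl)but-1-en-1-yl trifluoromethanesulfonate, via potassium enolate 18 (not isolated)
Conditions: KN(SiMe3)2 (1.05 equiv), THF, −78 °C; PhNTf2 (1.1 equiv), −78 → 0 °C; H2O
Reagents that add atoms: N-phenylbis(trifluoromethanesulfonimide) (PhNTf2) O=S(=O)(N(c1ccccc1)S(=O)(=O)C(F)(F)F)C(F)(F)F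
Why: Kinetic deprotonation of the aryl ketone at its only α-position (the CH2) should give the Z(O)-enolate, in which the C3 substituent avoids the benzofuranyl group, and O-sulfonylation by PhNTf2 traps it as the Z-enol triflate; the C3 stereocentre is not α to the carbonyl and stays untouched as long as no excess base remains.

Step 8
Reactants: 19 (1Z,3S)-1-[5-bromo-6-(methoxymethoxy)-1-benzofuran-2-yl]-3-(7-methoxy-2,2-dimethyl-2H-chromen-6-yl)but-1-en-1-yl trifluoromethanesulfonate
Product: 20 5-bromo-6-(methoxymethoxy)-2-[(2E,4S)-4-(7-methoxy-2,2-dimethyl-2H-chromen-6-yl)pent-2-en-2-yl]-1-benzofuran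
Conditions: Me2CuLi (3 equiv, from MeLi and CuI), THF/Et2O, −20 → 0 °C; aq. NH4Cl/NH3
Reagents that add atoms: Me2CuLi [Li+].C[Cu-]C (made in the flask from methyllithium C[Li] and CuI)
Why: Coupling of an enol triflate with a lithium dialkylcuprate replaces OTf by methyl with retention of alkene geometry, so the Z-triflate should give the E-alkene, while the aryl bromide reacts far more slowly with the cuprate at or below 0 °C.

Step 9
Reactants: 20 5-bromo-6-(methoxymethoxy)-2-[(2E,4S)-4-(7-methoxy-2,2-dimethyl-2H-chromen-6-yl)pent-2-en-2-yl]-1-benzofuran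
Product: 23 1-{6-hydroxy-2-[(2E,4S)-4-(7-methoxy-2,2-dimethyl-2H-chromen-6-yl)pent-2-en-2-yl]-1-benzofuran-5-yl}ethan-1-one, via enol ether 21 (not isolated), via MOM ketone 22 (not isolated)
Conditions: tributyl(1-ethoxyvinyl)stannane (1.5 equiv), Pd(PPh3)4 (5 mol %), toluene, 100 °C; then 2 M aq. HCl, THF, rt
Reagents that add atoms: tributyl(1-ethoxyvinyl)stannane CCCC[Sn](CCCC)(CCCC)C(=C)OCC; water O
Why: Stille coupling of the aryl bromide, after oxidative addition to zerovalent palladium, installs a masked acetyl group, and the aqueous acid then hydrolyses the enol ether to the methyl ketone and cleaves the MOM acetal to a phenol hydrogen-bonded to the new ortho-acetyl group; neither the allylic stereocentre nor the alkene geometry takes part.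

**Compound list**

1 | 4-bromo-3-methoxyphenol | COc1cc(O)ccc1Br | starting material
2 | 3-methylbut-2-enal | CC(C)=CC=O | starting material
3 | 6-bromo-7-methoxy-4-(2-methylprop-1-en-1-yl)-2-phenyl-4H-1,3,2-benzodioxaborinine (racemic) | COc1cc2OB(c3ccccc3)OC(C=C(C)C)c2cc1Br | intermediate
4 | 4-bromo-3-methoxy-6-(3-methylbut-2-en-1-ylidene)cyclohexa-2,4-dien-1-one | COC1=CC(=O)C(=CC=C(C)C)C=C1Br | intermediate
5 | 6-bromo-7-methoxy-2,2-dimethyl-2H-chromene | COc1cc2c(cc1Br)C=CC(C)(C)O2 | intermediate
6 | (7-methoxy-2,2-dimethyl-2H-chromen-6-yl)lithium | [Li]c1cc2C=CC(C)(C)Oc2cc1OC | intermediate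
7 | 7-methoxy-2,2-dimethyl-2H-chromene-6-carbaldehyde | COc1cc2c(cc1C=O)C=CC(C)(C)O2 | intermediate
8 | 5-bromo-2,4-dihydroxybenzaldehyde | O=Cc1cc(Br)c(O)cc1O | starting material
9 | 5-bromo-2-hydroxy-4-(methoxymethoxy)benzaldehyde | COCOc1cc(O)c(C=O)cc1Br | intermediate
10 | chloroacetone | CC(=O)CCl | starting material
11 | 5-bromo-4-(methoxymethoxy)-2-(2-oxopropoxy)benzaldehyde | CC(=O)COc1cc(OCOC)c(Br)cc1C=O | intermediate
12 | 1-[5-bromo-3-hydroxy-6-(methoxymethoxy)-2,3-dihydro-1-benzofuran-2-yl]ethan-1-one (diastereomer mixture) | CC(=O)C1Oc2cc(OCOC)c(Br)cc2C1O | intermediate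
13 | 1-[5-bromo-6-(methoxymethoxy)-1-benzofuran-2-yl]ethan-1-one | CC(=O)c1cc2cc(Br)c(OCOC)cc2o1 | intermediate
14 | 1-[5-bromo-6-(methoxymethoxy)-1-benzofuran-2-yl]-3-hydroxy-3-(7-methoxy-2,2-dimethyl-2H-chromen-6-yl)propan-1-one (racemic) | COc1cc2c(cc1C(O)CC(=O)c1cc3cc(Br)c(OCOC)cc3o1)C=CC(C)(C)O2 | intermediate
15 | (E)-1-[5-bromo-6-(methoxymethoxy)-1-benzofuran-2-yl]-3-(7-methoxy-2,2-dimethyl-2H-chromen-6-yl)prop-2-en-1-one | COc1cc2c(cc1/C=C/C(=O)c1cc3cc(Br)c(OCOC)cc3o1)C=CC(C)(C)O2 | intermediate
16 | methylzinc (1Z,3S)-1-[5-bromo-6-(methoxymethoxy)-1-benzofuran-2-yl]-3-(7-methoxy-2,2-dimethyl-2H-chromen-6-yl)but-1-en-1-olate | COc1cc2c(cc1[C@@H](C)/C=C(\O[Zn]C)c1cc3cc(Br)c(OCOC)cc3o1)C=CC(C)(C)O2 | intermediate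
17 | (3S)-1-[5-bromo-6-(methoxymethoxy)-1-benzofuran-2-yl]-3-(7-methoxy-2,2-dimethyl-2H-chromen-6-yl)butan-1-one | COc1cc2c(cc1[C@@H](C)CC(=O)c1cc3cc(Br)c(OCOC)cc3o1)C=CC(C)(C)O2 | intermediate
18 | potassium (1Z,3S)-1-[5-bromo-6-(methoxymethoxy)-1-benzofuran-2-yl]-3-(7-methoxy-2,2-dimethyl-2H-chromen-6-yl)but-1-en-1-olate | COc1cc2c(cc1[C@@H](C)/C=C(\[O-])c1cc3cc(Br)c(OCOC)cc3o1)C=CC(C)(C)O2.[K+] | intermediate
19 | (1Z,3S)-1-[5-bromo-6-(methoxymethoxy)-1-benzofuran-2-yl]-3-(7-methoxy-2,2-dimethyl-2H-chromen-6-yl)but-1-en-1-yl trifluoromethanesulfonate | COc1cc2c(cc1[C@@H](C)/C=C(\OS(=O)(=O)C(F)(F)F)c1cc3cc(Br)c(OCOC)cc3o1)C=CC(C)(C)O2 | intermediate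
20 | 5-bromo-6-(methoxymethoxy)-2-[(2E,4S)-4-(7-methoxy-2,2-dimethyl-2H-chromen-6-yl)pent-2-en-2-yl]-1-benzofuran | COc1cc2c(cc1[C@@H](C)/C=C(\C)c1cc3cc(Br)c(OCOC)cc3o1)C=CC(C)(C)O2 | intermediate
21 | 5-(1-ethoxyethenyl)-6-(methoxymethoxy)-2-[(2E,4S)-4-(7-methoxy-2,2-dimethyl-2H-chromen-6-yl)pent-2-en-2-yl]-1-benzofuran | COc1cc2c(cc1[C@@H](C)/C=C(\C)c1cc3cc(C(=C)OCC)c(OCOC)cc3o1)C=CC(C)(C)O2 | intermediate
22 | 1-{6-(methoxymethoxy)-2-[(2E,4S)-4-(7-methoxy-2,2-dimethyl-2H-chromen-6-yl)pent-2-en-2-yl]-1-benzofuran-5-yl}ethan-1-one | COc1cc2c(cc1[C@@H](C)/C=C(\C)c1cc3cc(C(C)=O)c(OCOC)cc3o1)C=CC(C)(C)O2 | intermediate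
23 | 1-{6-hydroxy-2-[(2E,4S)-4-(7-methoxy-2,2-dimethyl-2H-chromen-6-yl)pent-2-en-2-yl]-1-benzofuran-5-yl}ethan-1-one | COc1cc2c(cc1[C@@H](C)/C=C(\C)c1cc3cc(C(C)=O)c(O)cc3o1)C=CC(C)(C)O2 | target

**Step count and risks**

Total steps: 9. Longest linear sequence: 7 steps (steps 1, 2, 5, 6, 7, 8, 9; the branch through steps 3 and 4 is equally long).

Steps most likely to fail:

1. Step 6. Methyl transfer to an electron-rich, ortho-substituted β-aryl enone may be slow, so that zinc enolate 16 adds to unreacted 15 (Michael oligomerisation), and enantioface discrimination may be insufficient. The fallback forms the aryl–C3 bond instead of the methyl–C3 bond; it sets out from bromide 5 and ketone 13 and comes back at ketone 17. Bromide 5 is lithiated as in step 2 and aryllithium 6 is quenched with B(OMe)3 and then water to give (7-methoxy-2,2-dimethyl-2H-chromen-6-yl)boronic acid F1. Ketone 13 is deprotonated with LiN(i-Pr)2 (THF, −78 °C) and treated with acetaldehyde to give racemic 1-[5-bromo-6-(methoxymethoxy)-1-benzofuran-2-yl]-3-hydroxybutan-1-one F2. MsCl/Et3N converts F2 through 4-[5-bromo-6-(methoxymethoxy)-1-benzofuran-2-yl]-4-oxobutan-2-yl methanesulfonate F3 into (E)-1-[5-bromo-6-(methoxymethoxy)-1-benzofuran-2-yl]but-2-en-1-one F4. Hayashi–Miyaura addition of F1 (in excess, to offset protodeboronation) to F4 with Rh(acac)(C2H4)2 and the BINAP enantiomer that delivers the aryl group to the Si face of C3 of F4 (dioxane/H2O, 100 °C) should give 17.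

2. Step 8. Halogen–copper exchange at the aryl bromide, reduction of the triflate, or base-induced loss of triflic acid toward the alkyne may compete with methyl transfer. The fallback replaces the triflate/cuprate pair by carbonyl addition and dehydration; it sets out from ketone 17 and comes back at alkene 20. MeMgBr with anhydrous CeCl3 (THF, −78 °C) adds to the ketone to give (4S)-2-[5-bromo-6-(methoxymethoxy)-1-benzofuran-2-yl]-4-(7-methoxy-2,2-dimethyl-2H-chromen-6-yl)pentan-2-ol F5 as a mixture of C2 epimers. Dehydration with catalytic pyridinium p-toluenesulfonate in warm toluene passes through the benzofuran-stabilised tertiary cation and, under thermodynamic control, should give the conjugated E-alkene 20.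

3. Step 9. Oxidative addition of the electron-rich, ortho-alkoxy aryl bromide may be slow, leaving stannane homocoupling and protodestannylation to dominate, and the acid stage may isomerise the alkene or hydrate the chromene. The fallback replaces the palladium coupling by acylation of an organolithium; it sets out from bromide 20 and comes back at MOM ketone 22. n-BuLi (THF, −78 °C) exchanges the bromide to give {6-(methoxymethoxy)-2-[(2E,4S)-4-(7-methoxy-2,2-dimethyl-2H-chromen-6-yl)pent-2-en-2-yl]-1-benzofuran-5-yl}lithium F6, which is acylated with N-methoxy-N-methylacetamide to 22, isolated in this case. MOM removal with dilute HCl in MeOH at room temperature then gives 23.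

**Further compounds**

F1 | step 6 | (7-methoxy-2,2-dimethyl-2H-chromen-6-yl)boronic acid | COc1cc2c(cc1B(O)O)C=CC(C)(C)O2
F2 | step 6 | 1-[5-bromo-6-(methoxymethoxy)-1-benzofuran-2-yl]-3-hydroxybutan-1-one (racemic) | CC(O)CC(=O)c1cc2cc(Br)c(OCOC)cc2o1
F3 | step 6 | 4-[5-bromo-6-(methoxymethoxy)-1-benzofuran-2-yl]-4-oxobutan-2-yl methanesulfonate (racemic) | CC(OS(C)(=O)=O)CC(=O)c1cc2cc(Br)c(OCOC)cc2o1
F4 | step 6 | (E)-1-[5-bromo-6-(methoxymethoxy)-1-benzofuran-2-yl]but-2-en-1-one | C/C=C/C(=O)c1cc2cc(Br)c(OCOC)cc2o1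
F5 | step 8 | (4S)-2-[5-bromo-6-(methoxymethoxy)-1-benzofuran-2-yl]-4-(7-methoxy-2,2-dimethyl-2H-chromen-6-yl)pentan-2-ol (both C2 epimers) | COc1cc2c(cc1[C@@H](C)CC(C)(O)c1cc3cc(Br)c(OCOC)cc3o1)C=CC(C)(C)O2
F6 | step 9 | {6-(methoxymethoxy)-2-[(2E,4S)-4-(7-methoxy-2,2-dimethyl-2H-chromen-6-yl)pent-2-en-2-yl]-1-benzofuran-5-yl}lithium | COc1cc2c(cc1[C@@H](C)/C=C(\C)c1cc3cc([Li])c(OCOC)cc3o1)C=CC(C)(C)O2
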